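Slowness can be measured against another run: you ask how many minutes a flask needs to reach the same Q.

| setting | south-west | north-west | winter | midnight |
|---|---|---|---|---|
| D | 0.56 M | 0.56 M | 0.84 M | 0.84 M |
| L | 0.56 M | 0.56 M | 0.84 M | 0.84 M |
| G | 2.52 M | 2.52 M | 2.52 M | 2.52 M |
| temperature | 29 °C | 37 °C | 25 °C | 40 °C |
| remark | run made earlier | run made earlier |  |  |
| time |  |  | 80 min | 80 min |

- G is single-handed; D and L are mirror images of each other, charged as a racemate, each of them at the stated concentration
- the numbers in the tables scatter by 1 percentage point (one standard deviation)
- the handed part of G does not stay in what it makes, so the products of the two hands are mirror images too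

1. the flask that comes out highest in amount of Q, in percent of the D and L together charged, or "all alike" when all lie within 1.5 percentage points (winter / midnight / all alike)
2. Q at the end, in percent of the D and L together charged, winter
3. Q at the end, in percent of the D and L together charged, midnight

- south-west (time / min: Q / %): 10.0: 15.2; 30.0: 35.3; 50.0: 47.5; 80.0: 58.1
- north-west (time / min: Q / %): 6.00: 17.8; 15.0: 35.1; 30.0: 52.6; 40.0: 57.3

(scatter of a reading: 1 percentage point)

Read the two tables against each other. The south-west run at 29 °C shows 35.3% of Q at 30.0 min, and the north-west run at 37 °C shows 35.1% at 15.0 min, the same Q within the scatter of 1 percentage point. The last rows repeat this: 58.1% at 80.0 min against 57.3% at 40.0 min. So the warmer run keeps a faster clock, and I call 2.00 the stretch, the factor by which that step of temperature shortens the time to a given Q; it is a reading. If each equal step of temperature multiplies the clock by the stretch, then the times of winter and midnight convert into south-west minutes, a time-temperature shift.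

Winter, at 25 °C, lies below the south-west temperature, so its 80 min count as 56.6 min. That falls between the rows at 50.0 min and 80.0 min, and a straight line between them gives 49.8%. I expect winter somewhat below this estimate, since [D] is 0.84 M, more than 0.56 M, at the same [G], which draws on G harder. Midnight, at 40 °C, counts 207 min, past the last row, so the table holds no reading to read it from, and I expect midnight to come out highest, as it counts more south-west minutes than winter.

The forecast says midnight, with winter at 47% (42% to 52%) and midnight at 76% (66% to 85%), on the same clock: “The 37 °C curve is the same curve with time roughly halved”. Its winter lies below my line, and its midnight is what first order to completion gives through the last north-west reading, whereas I give no number for midnight.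

The simulation gives midnight as highest, with winter at 46.0% and midnight at 69.6%, so the forecast's midnight stands 6.4 points too high.

    E → J (k = 0.00190 s⁻¹, Ea = 84.0 kJ mol⁻¹)
    G + L → X (k = 1.40 × 10⁻⁵ M⁻¹ s⁻¹, Ea = 83.0 kJ mol⁻¹)
    D ⇌ E (K = 0.0250, k = 8.80 × 10⁻⁴ s⁻¹, Ea = 98.0 kJ mol⁻¹, ΔH = −8.00 kJ mol⁻¹)
    G + D → Q (k = 1.70 × 10⁻⁴ M⁻¹ s⁻¹, Ea = 70.0 kJ mol⁻¹)
    E → Z (k = 5.40 × 10⁻⁴ s⁻¹, Ea = 88.0 kJ mol⁻¹)
    L ⇌ E (K = 0.0250, k = 8.80 × 10⁻⁴ s⁻¹, Ea = 98.0 kJ mol⁻¹, ΔH = −8.00 kJ mol⁻¹)
    (constants at 25 °C)

In winter the line's 49.8% met 46.0%, which is 3.9 points lower. Now take the stretch of 2.00 to a neighbour, a repeat of midnight at 15 °C with amounts and time held. Its 80 min count as 23.8 min on the south-west clock, which falls between the rows at 10.0 min and 30.0 min. The straight line there gives 29.1%. The neighbour ends with Q at 25.2%, which is 3.9 points under its line.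

The earlier runs and the new flask are simulated with made-up constants; scatter was added.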